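Follow the catalyst.

| flask | substrate | free catalyst | remark | time |
|---|---|---|---|---|
| blue | 0.050 M | 0.50 mM | run made earlier |  |
| violet | 0.10 M | 0.50 mM | run made earlier |  |
| summer | 0.050 M | 0.50 mM | a closed flask charged with all of it at once and left for 2.0 min | 2.0 min |
| dawn | 0.050 M (fed, over 1.60 min) | 0.50 mM | all but substrate at the start; substrate goes in evenly over 1.60 min, the run ends at 2.0 min | 2.0 min |
| autumn | 0.050 M | 0.50 mM | one stirred flow tank at steady state, fed with the mixture as stated, mean residence time 2.0 min |  |
| dusk | 0.050 M | 0.50 mM | plug flow through a tube for 2.0 min, no back-mixing | 2.0 min |

| run | time / s | target / % | substrate / % |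
|---|---|---|---|
| blue | 10.0 | 38.6 | 44.6 |
| blue | 25.0 | 32.7 | 37.9 |
| blue | 50.0 | 28.3 | 33.2 |
| blue | 80.0 | 29.2 | 30.6 |
| violet | 10.0 | 40.1 | 44.9 |
| violet | 15.0 | 36.7 | 43.1 |
| violet | 25.0 | 34.1 | 38.0 |

(scatter of a reading: 1 percentage point)

- the stated concentrations are those of everything mixed, before any reaction; amounts are the same in each set-up
- what was read earlier has a scatter of 1 percentage point, one standard deviation
- steps thought possible: substrate + free catalyst <-> target + free catalyst; target + free catalyst <-> isomer of the product + free catalyst; 2 free catalyst -> spent catalyst
- the feed brings no volume worth counting
- the earlier runs were made in a closed, stirred flask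

* the set-up with the highest amount of target at the outlet or at the end, in percent of the substrate put in ("none" if the first two lie within 2 percentage points) (summer / dawn / autumn / dusk / none)
* amount of target at the outlet or at the end, in percent of the substrate put in, summer
* amount of target at the outlet or at the end, in percent of the substrate put in, dawn
* amount of target at the outlet or at the end, in percent of the substrate put in, autumn
* amount of target at the outlet or at the end, in percent of the substrate put in, dusk

The free catalyst is charged at 1.00% of the substrate, and its own balance holds no substrate. With f the free fraction of its charge, and 1 − f spent: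

df/dt = −f·f/T, so f = 1/(1 + t/T)

At a given f, each step of the substrate is pseudo-first-order, so progress counts in catalyst-time, the integral of f. A portion put in at time s and read at t therefore matches a blue-run portion of age

age = (t − s)/(1 + s/T)

Now I read T from the blue run. Isomer is what the two columns miss: 16.8%, 29.4%, 38.5%, 40.2%. Its gain per second falls from 0.00840 s⁻¹ to 0.00364 s⁻¹ over the first two windows. The back step weighs isomer by a factor between none and the last target-to-isomer ratio, and I take half of that ratio: 0.363. Then (target − factor × isomer)/gain should grow in a straight line with time:

32.5 s, then 49.9 s

So T, the first half-life of the free catalyst as read, is 19.7 s.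

For dawn I take the mid-feed portion, s = 48.0 s:

age = 20.9 s, target between the blue readings = 34.3%

Summer and dusk lie past the last blue reading, so I hold them at 29.2%.

The weak link is the halved factor. Doubling T gives age 32.4 s and target 31.4%, still 2.2 percentage points above the figure held for summer and dusk, against a margin of 2 points. I commit to dawn.

The forecast gives 28% for summer, 28.8% for dawn, 29.5% for autumn and 28% for dusk, best none, holding that “Catalyst death isn't needed, though it can't be excluded”. I have no tank reckoning of my own; my dawn figure stands above its tank figure.

The flasks give 25.7% for summer, 33.3% for dawn, 30.3% for autumn and 25.7% for dusk, best dawn.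

    substrate + free catalyst ⇌ target + free catalyst, rate k1*[substrate]*[free catalyst] forward; the back reaction follows from the equilibrium constant (K = 0.877, k = 3930 L mol⁻¹ s⁻¹)
    target + free catalyst ⇌ isomer of the product + free catalyst, rate k2*[free catalyst]*[target] forward; the back reaction follows from the equilibrium constant (K = 2.22, k = 106 L mol⁻¹ s⁻¹)
    2 free catalyst → spent catalyst (k = 38.9 L mol⁻¹ s⁻¹)

Dawn read at 5.0 min takes the same reckoning with the same T: its mid-feed portion has age 73.2 s, which falls between the blue readings at 50.0 s and 80.0 s, of 28.3% and 29.2% target. That flask holds 26.8% target beside 30.6% substrate.

The earlier runs and the new flask were generated by integration on assumed constants; the scatter is artificial.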